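# Proposed synthesis of 5,7-dihydroxy-2',3',4',5'-tetramethoxyflavone (16) by squarate ring expansion

## The problem

Compound 16 is a flavone: rings A and C are fused as a benzopyran-4-one, and ring B is attached to C2 of ring C through one sp2–sp2 bond to C1'. The molecule has no stereocentre, so nothing needs to be controlled and nothing can exert control; the stereogenic atoms that appear on the way are racemic and are erased. The real task is the oxygen pattern. Ring A has the common phloroglucinol arrangement with free hydroxyls on C5 and C7, whereas ring B carries four adjacent methoxyls on C2', C3', C4' and C5', an arrangement that ordinary benzaldehydes and benzoic acids do not offer. Six phenolic oxygens must be sorted so that exactly the four on ring B are methylated, which means ring A must be masked with groups that come off without touching aryl methyl ethers. Three groups limit the choice of reagents: the pyranone, which hard nucleophiles attack at C2 and strong base opens; the 5-hydroxyl/C4-carbonyl chelate, beside which Lewis acids cleave ethers with little discrimination; and any electron-rich hydroquinone met en route, which air turns into a quinone. The feature that opens the key step is that C2' to C5' are four contiguous oxygen-bearing carbons, the same carbon–oxygen array as a squaric ester, while C1' and C6' form a two-carbon unit that can be an alkene already bonded to C2. A 4-alkenyl-4-hydroxy-2,3-dimethoxycyclobutenone therefore holds all six carbons of ring B in the right order, and only the C1'–C2' bond has to be made to close the ring.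

## Retrosynthesis

**16 back to 14.** The two O–benzyl bonds on ring A and the methyl groups on O2' and O5' are cut first, leading through the tetramethyl ether 15 to the hydroquinone 14. Benzyl is chosen for ring A because hydrogenolysis removes it without affecting aryl methyl ethers; a Lewis-acid deprotection next to the C4 carbonyl would not be trusted to spare the ring B methoxyls. The two late methyl groups are placed on exactly the oxygens that the ring-forming step releases as free phenols, so no selectivity among phenols is asked of the methylation: in 14 both ring A oxygens are blocked and both free hydroxyls are to be methylated.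

**14 back to 11.** Ring B is opened at C1'–C2', and C2' is reconnected to C5' as a four-membered ring. This gives the 4-alkenyl-4-hydroxycyclobutenone 11, with the dienylketene 12 and the cyclohexadienone 13 as the intermediates of the forward ring expansion. The neighbouring cut, the C2–C1' bond, would need a metallated 1,2,3,4-tetramethoxybenzene, which only moves the problem of the unusual arene into a building block. The cut chosen removes the arene altogether: the four oxygens come from a squarate, and C1' and C6' from an alkene. The forward reaction must open the cyclobutenone with the alkenyl arm turned toward the ketene and must tolerate a chromone on the alkene terminus.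

**11 back to 10 and 6.** The bond between the alkene carbon and C2 of the chromone is cut, giving the vinylstannane 10 and the 2-iodochromone 6 as partners for a Stille coupling. A Heck reaction of the plain vinyl carbinol would need base and warming on a substrate that rearranges on heating. Adding a chromone-bearing vinyl metal to the squarate is excluded, because the pyranone does not survive organolithium reagents. The Stille reaction can run at room temperature under neutral conditions, and the alkene geometry is fixed in the stannane. The forward reaction must proceed well below the temperature at which 10 and 11 open.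

**10 back to 8 and 7.** The bond between the carbinol carbon and the alkene is cut, giving dimethyl squarate 8 and the distannane 7, which delivers the vinyllithium 9 by tin–lithium exchange. Both carbonyls of 8 are equivalent, so the addition has no regiochemical question. It must stop after one addition and must keep the E-stannane intact.

**6 back to 1.** The C2–I bond is traced to a C2–H bond of the chromone 4 through the zinc intermediate 5. Ring C of 4 is cut at O1–C2 and C2–C3 to the enaminone 3 and then to the acetophenone 2, whose one-carbon unit comes from an amide acetal. Compound 2 is the dibenzyl ether of commercial 2,4,6-trihydroxyacetophenone 1. This branch uses only standard chromone chemistry. The single demand is that metallation of 4 occurs at C2 and not at C3 or on ring A.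

## Roads not taken

**Alternative 1:** The cut is at C4a–C5 of ring A. In the forward direction the 2-pyranone A2 would be opened by a magnesium alkoxide to the triketo ester A3. Its methylene between the two ketones (future C4a) would acylate onto the ester carbon (future C5), and aromatisation would give the chalcone A1. An oxidative cyclisation of A1 would then deliver 16.
- Merits: it follows the biosynthetic folding, needs no protecting groups and ends one step after A1.
- Weak points: it spends its key step on ring A, the one part of the molecule that is commercially available ready-made as 1. The poly-β-carbonyl chain can also close in the aldol mode or back to a pyranone. A1 has three free phenols, so the oxidative closure must choose between flavone, flavanone and aurone. The 2,3,4,5-tetraoxygenated ring must be brought in prefabricated in A2, which is the hard part of the target.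
- Comparison: if a tetramethoxyaryl building block is at hand, this road is shorter than the eight steps proposed here and uses no tin. The chosen plan sets against it that ring B is built from a commodity C4 unit with its oxygen pattern fixed by construction, and that no step has an open regiochemical question.

**Alternative 2:** The cuts are at C8a–O1 and C4a–C4. In the forward direction fluoride would release a 3,5-bis(benzyloxy)aryne from the silyl triflate A6. The aryne would insert into the C–O bond of the arylpropiolic acid A5 to give the ortho-hydroxyaryl ynone A4, and 6-endo closure of A4 would give 15.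
- Merits: it is convergent. The aryne distortion caused by the flanking benzyloxy group should direct the carboxylate oxygen to the remote aryne carbon, which places the acyl group between the two oxygens as required.
- Weak points: A6 takes several steps from a desymmetrised phloroglucinol. A5 again needs a tetramethoxyaryl halide. The ynone is a Michael acceptor exposed to fluoride and carboxylate, and its closure can also run 5-exo to an aurone.
- Comparison: the step count would be similar to the chosen plan, and the convergence is equal. It has no advantage in the supply of ring B, which is where the chosen plan is stronger.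

**Alternative 3:** The cut is at O1–C8a. In the forward direction the enol oxygen of the diketone A8 would displace an ortho fluoride under a carbonate base and close ring C to the difluoroflavone A7. The two remaining fluorides, ortho and para to the C4 carbonyl, would then be exchanged for benzyloxy groups to reach 15.
- Merits: the ring closure is robust, the fluorides serve as masked hydroxyls, and nothing is thermally fragile.
- Weak points: two alkoxide substitutions are needed on a pyranone that alkoxides can also attack at C2, the second at the hindered C5. A8 requires a 2,3,4,5-tetramethoxybenzoyl unit.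
- Comparison: this road is probably shorter and operationally simpler than the chosen one and avoids tin, and in that respect it is better. The chosen plan sets against it independence from any prefabricated tetraoxygenated arene and the absence of late nucleophilic substitutions on the base-sensitive core.

Key step: step 6

## Route

Assumption: the chromonyl group on the alkene terminus of 11 is taken not to divert the ring expansion, so that 11 behaves like simpler 4-alkenyl-4-hydroxycyclobutenones; TMPZnCl·LiCl in THF and the distannane 7 are taken as purchasable.

Step 1
Reactants: 1 2,4,6-trihydroxyacetophenone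
Product: 2 1-[2,4-bis(benzyloxy)-6-hydroxyphenyl]ethan-1-one
Conditions: BnBr (2.1 equiv), K2CO3, DMF, 0 to 23 °C
Reagents that add atoms: benzyl bromide, BrCc1ccccc1
Why: Williamson etherification; the 4-hydroxyl and one ortho hydroxyl react, while the remaining ortho hydroxyl is held in a hydrogen bond to the ketone and is the least nucleophilic, so limiting the bromide to about two equivalents should stop at the dibenzyl ether.

Step 2
Reactants: 2 1-[2,4-bis(benzyloxy)-6-hydroxyphenyl]ethan-1-one
Product: 4 5,7-bis(benzyloxy)-4H-chromen-4-one, via enaminone 3 (not isolated)
Conditions: Me2NCH(OMe)2, toluene, 100 °C; then conc. HCl, CH2Cl2, 40 °C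
Reagents that add atoms: N,N-dimethylformamide dimethyl acetal, COC(OC)N(C)C
Why: Condensation of the acetyl methyl with the amide acetal gives the vinylogous amide 3; acid then promotes conjugate addition of the phenol and loss of dimethylamine (addition–elimination), the standard enaminone route to 2,3-unsubstituted chromones, and benzyl ethers tolerate the brief two-phase acid treatment.

Step 3
Reactants: 4 5,7-bis(benzyloxy)-4H-chromen-4-one
Product: 6 5,7-bis(benzyloxy)-2-iodo-4H-chromen-4-one, via chromon-2-ylzinc chloride 5 (not isolated)
Conditions: TMPZnCl·LiCl (1.3 equiv), THF, −30 to 23 °C; then I2, THF, 0 °C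
Reagents that add atoms: iodine, II
Why: Directed C–H zincation with a hindered TMP zinc amide followed by iodolysis; without an added Lewis acid the base should remove the C2 hydrogen, the most acidic vinylic hydrogen because it lies next to the ring oxygen at the β-position of the enone, and the mild zinc reagent does not add to the carbonyl or open the pyranone.

Step 4
Reactants: 7 (E)-1,2-bis(tributylstannyl)ethene; 8 dimethyl squarate (3,4-dimethoxycyclobut-3-ene-1,2-dione)
Product: 10 racemic 4-hydroxy-2,3-dimethoxy-4-[(E)-2-(tributylstannyl)ethenyl]cyclobut-2-en-1-one, via (E)-2-(tributylstannyl)vinyllithium 9 (not isolated)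
Conditions: n-BuLi (1.0 equiv), THF, −78 °C; then cannulated into 8, THF, −78 °C; NH4Cl aq, −78 °C
Reagents that add atoms: none
Why: Tin–lithium exchange gives the E-vinyllithium with retention, and its 1,2-addition to one of the two equivalent carbonyls of the squarate is the standard entry to 4-alkenyl-4-hydroxycyclobutenones; inverse addition and a cold quench should prevent a second addition, and the carbinol centre forms racemic, which is of no consequence because it is destroyed in step 6.

Step 5
Reactants: 10 racemic 4-hydroxy-2,3-dimethoxy-4-[(E)-2-(tributylstannyl)ethenyl]cyclobut-2-en-1-one; 6 5,7-bis(benzyloxy)-2-iodo-4H-chromen-4-one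
Product: 11 racemic 4-[(E)-2-(5,7-bis(benzyloxy)-4-oxo-4H-chromen-2-yl)ethenyl]-4-hydroxy-2,3-dimethoxycyclobut-2-en-1-one
Conditions: Pd2(dba)3 (cat.), AsPh3, CuI (cat.), DMF, 23 °C, dark
Reagents that add atoms: none
Why: Stille coupling; the C2 iodide is a β-iodo enone and should add oxidatively to zerovalent palladium with ease, the AsPh3/CuI combination allows room temperature, far below the temperature at which the cyclobutenone opens, and the E geometry is transferred from tin with retention under neutral conditions that leave the free carbinol alone.

Step 6
Reactants: 11 racemic 4-[(E)-2-(5,7-bis(benzyloxy)-4-oxo-4H-chromen-2-yl)ethenyl]-4-hydroxy-2,3-dimethoxycyclobut-2-en-1-one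
Product: 14 5,7-bis(benzyloxy)-2-(2,5-dihydroxy-3,4-dimethoxyphenyl)-4H-chromen-4-one, via dienylketene 12 (not isolated), via cyclohexadienone 13 (not isolated)
Conditions: toluene (degassed), 110 °C, Ar; concentrated and used directly
Reagents that add atoms: none
Why: Heating should open the cyclobutenone by conrotatory four-electron electrocyclic cleavage of the bond between the carbonyl carbon and the carbinol carbon, giving the dienylketene 12. The step needs torquoselectivity: the hydroxyl, a donor, rotates outward, so the alkenyl arm turns inward and comes to lie cis to the ketene, and the substrate secures this by carrying the donor and the π-substituent on the same carbon. A disrotatory six-electron electrocyclisation of 12 then joins the ketene carbon (future C2') to the chromone-bearing alkene carbon (future C1'), closing ring B as a six-membered carbocycle in the cyclohexadienone 13. The E geometry set in step 5 puts hydrogen, not the chromone, on the inside of the cyclising triene. The only new stereocentre, the sp3 carbon of 13, is racemic and is erased at once by enolisation to the aromatic hydroquinone 14, as is the carbinol centre of 11. The competing path, inward rotation of the hydroxyl followed by lactonisation of the ketene to a butenolide, is disfavoured by the same electronic preference. The closest known reaction type is the Moore rearrangement of squarate-derived 4-alkenyl-4-hydroxycyclobutenones to hydroquinones. Exclusion of air should keep the electron-rich hydroquinone from going on to the quinone.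

Step 7
Reactants: 14 5,7-bis(benzyloxy)-2-(2,5-dihydroxy-3,4-dimethoxyphenyl)-4H-chromen-4-one
Product: 15 5,7-bis(benzyloxy)-2-(2,3,4,5-tetramethoxyphenyl)-4H-chromen-4-one
Conditions: Me2SO4, K2CO3, acetone (degassed), 56 °C, Ar
Reagents that add atoms: dimethyl sulfate, COS(=O)(=O)OC
Why: Williamson O-methylation of both phenols; no other hydroxyl is free, so no selectivity is required, and the inert atmosphere protects the hydroquinone anion until both oxygens are capped.

Step 8
Reactants: 15 5,7-bis(benzyloxy)-2-(2,3,4,5-tetramethoxyphenyl)-4H-chromen-4-one
Product: 16 5,7-dihydroxy-2-(2,3,4,5-tetramethoxyphenyl)-4H-chromen-4-one (5,7-dihydroxy-2',3',4',5'-tetramethoxyflavone)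
Conditions: H2 (1 atm), Pd/C, EtOAc–MeOH, 23 °C
Reagents that add atoms: none
Why: Hydrogenolysis of aryl benzyl ethers over palladium on carbon; aryl methyl ethers are inert and the C2–C3 double bond of the pyranone, a vinylogous ester conjugated to both rings, should be reduced much more slowly, so the reaction is stopped once two equivalents of hydrogen are taken up.

## Compound list

1 | 2,4,6-trihydroxyacetophenone | CC(=O)c1c(O)cc(O)cc1O | starting material
2 | 1-[2,4-bis(benzyloxy)-6-hydroxyphenyl]ethan-1-one | CC(=O)c1c(O)cc(OCc2ccccc2)cc1OCc1ccccc1 | intermediate
3 | (E)-1-[2,4-bis(benzyloxy)-6-hydroxyphenyl]-3-(dimethylamino)prop-2-en-1-one | CN(C)/C=C/C(=O)c1c(O)cc(OCc2ccccc2)cc1OCc1ccccc1 | intermediate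
4 | 5,7-bis(benzyloxy)-4H-chromen-4-one | O=c1ccoc2cc(OCc3ccccc3)cc(OCc3ccccc3)c12 | intermediate
5 | [5,7-bis(benzyloxy)-4-oxo-4H-chromen-2-yl]zinc chloride (LiCl complex) | O=c1cc([Zn]Cl)oc2cc(OCc3ccccc3)cc(OCc3ccccc3)c12 | intermediate
6 | 5,7-bis(benzyloxy)-2-iodo-4H-chromen-4-one | O=c1cc(I)oc2cc(OCc3ccccc3)cc(OCc3ccccc3)c12 | intermediate
7 | (E)-1,2-bis(tributylstannyl)ethene | CCCC[Sn](CCCC)(CCCC)/C=C/[Sn](CCCC)(CCCC)CCCC | starting material
8 | dimethyl squarate (3,4-dimethoxycyclobut-3-ene-1,2-dione) | COC1=C(OC)C(=O)C1=O | starting material
9 | (E)-2-(tributylstannyl)vinyllithium | [Li]/C=C/[Sn](CCCC)(CCCC)CCCC | intermediate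
10 | racemic 4-hydroxy-2,3-dimethoxy-4-[(E)-2-(tributylstannyl)ethenyl]cyclobut-2-en-1-one | COC1=C(OC)C(O)(/C=C/[Sn](CCCC)(CCCC)CCCC)C1=O | intermediate
11 | racemic 4-[(E)-2-(5,7-bis(benzyloxy)-4-oxo-4H-chromen-2-yl)ethenyl]-4-hydroxy-2,3-dimethoxycyclobut-2-en-1-one | COC1=C(OC)C(O)(/C=C/c2cc(=O)c3c(OCc4ccccc4)cc(OCc4ccccc4)cc3o2)C1=O | intermediate
12 | (3Z,5E)-6-[5,7-bis(benzyloxy)-4-oxo-4H-chromen-2-yl]-4-hydroxy-2,3-dimethoxyhexa-1,3,5-trien-1-one | O=C=C(OC)/C(OC)=C(\C=C\c1cc(=O)c2c(OCc3ccccc3)cc(OCc3ccccc3)cc2o1)O | intermediate
13 | racemic 6-[5,7-bis(benzyloxy)-4-oxo-4H-chromen-2-yl]-4-hydroxy-2,3-dimethoxycyclohexa-2,4-dien-1-one | O=C1C(OC)=C(OC)C(O)=CC1c1cc(=O)c2c(OCc3ccccc3)cc(OCc3ccccc3)cc2o1 | intermediate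
14 | 5,7-bis(benzyloxy)-2-(2,5-dihydroxy-3,4-dimethoxyphenyl)-4H-chromen-4-one | COc1c(O)cc(-c2cc(=O)c3c(OCc4ccccc4)cc(OCc4ccccc4)cc3o2)c(O)c1OC | intermediate
15 | 5,7-bis(benzyloxy)-2-(2,3,4,5-tetramethoxyphenyl)-4H-chromen-4-one | COc1cc(-c2cc(=O)c3c(OCc4ccccc4)cc(OCc4ccccc4)cc3o2)c(OC)c(OC)c1OC | intermediate
16 | 5,7-dihydroxy-2-(2,3,4,5-tetramethoxyphenyl)-4H-chromen-4-one | COc1cc(-c2cc(=O)c3c(O)cc(O)cc3o2)c(OC)c(OC)c1OC | target

## Step count and risks

Total: 8 steps. Longest linear sequence: 7 steps (steps 1, 2, 3, 5, 6, 7, 8 from 1); the squarate branch contributes one step (step 4).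

**Step 6 (key step).** The most likely failures are rotation of the hydroxyl inward during ring opening, which leads to lactonisation of the ketene instead of ring closure, and oxidation of the free hydroquinone during the hot reaction or isolation. Both originate in the free carbinol hydroxyl. The fallback removes it before heating. Setting out from 11, the carbinol would be methylated with MeI and Ag2O in acetonitrile at 23 °C to racemic 4-[(E)-2-(5,7-bis(benzyloxy)-4-oxo-4H-chromen-2-yl)ethenyl]-2,3,4-trimethoxycyclobut-2-en-1-one F1. Thermolysis of F1 in toluene at 110 °C should then deliver the air-stable monophenol 5,7-bis(benzyloxy)-2-(2-hydroxy-3,4,5-trimethoxyphenyl)-4H-chromen-4-one F2, in which the former carbinol oxygen is already the 5'-methoxyl. Methylation of the one remaining phenol under the conditions of step 7 returns to the route at 15.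

**Step 3.** Metallation may occur at the wrong site (at C3 through delivery by the carbonyl, or on ring A between two alkoxy groups), or the iodide may be lost through addition–elimination at C2 during work-up. The fallback avoids C–H metallation. Setting out from 2, treatment with CS2 and t-BuOK in THF would close the ring to 5,7-bis(benzyloxy)-4-hydroxy-2H-chromene-2-thione F3. S-Methylation (MeI, K2CO3, acetone) would give 5,7-bis(benzyloxy)-2-(methylsulfanyl)-4H-chromen-4-one F4. A thioether–stannane cross-coupling of F4 with 10 (Pd(PPh3)4, CuBr·SMe2 as thiolate scavenger, THF, 50 °C; Liebeskind–Srogl type) would come back to the route at 11.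

**Step 4.** Incomplete tin–lithium exchange would leave butyllithium to add to the squarate, a second addition may occur, and the allylic stannyl carbinol may suffer protodestannylation on silica. The fallback builds the stannane after the addition. Setting out from 8, ethynylmagnesium bromide in THF at −78 °C would give racemic 4-ethynyl-4-hydroxy-2,3-dimethoxycyclobut-2-en-1-one F5. Palladium-catalysed hydrostannation (PdCl2(PPh3)2, Bu3SnH, THF, 0 °C) of this hindered tertiary propargylic alcohol should place tin on the terminal carbon by syn addition and so return to the route at 10.

**Step 5.** Transmetallation from tin next to the quaternary carbinol carbon may be slow, which would allow protodestannylation, homocoupling or reductive loss of the iodide to compete. The fallback forms the same bond without transmetallation. Setting out from 8, vinylmagnesium bromide in THF at −78 °C would give racemic 4-ethenyl-4-hydroxy-2,3-dimethoxycyclobut-2-en-1-one F6. A Heck reaction of F6 with 6 under mild phase-transfer conditions (Pd(OAc)2, Bu4NCl, NaHCO3, DMF, 40 °C) should give the linear E-alkene, because the quaternary carbinol carbon blocks the branched mode, and returns to the route at 11.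

## Further compounds

F1 | step 6 | racemic 4-[(E)-2-(5,7-bis(benzyloxy)-4-oxo-4H-chromen-2-yl)ethenyl]-2,3,4-trimethoxycyclobut-2-en-1-one | COC1=C(OC)C(OC)(/C=C/c2cc(=O)c3c(OCc4ccccc4)cc(OCc4ccccc4)cc3o2)C1=O
F2 | step 6 | 5,7-bis(benzyloxy)-2-(2-hydroxy-3,4,5-trimethoxyphenyl)-4H-chromen-4-one | COc1cc(-c2cc(=O)c3c(OCc4ccccc4)cc(OCc4ccccc4)cc3o2)c(O)c(OC)c1OC
F3 | step 3 | 5,7-bis(benzyloxy)-4-hydroxy-2H-chromene-2-thione | Oc1cc(=S)oc2cc(OCc3ccccc3)cc(OCc3ccccc3)c12
F4 | step 3 | 5,7-bis(benzyloxy)-2-(methylsulfanyl)-4H-chromen-4-one | CSc1cc(=O)c2c(OCc3ccccc3)cc(OCc3ccccc3)cc2o1
F5 | step 4 | racemic 4-ethynyl-4-hydroxy-2,3-dimethoxycyclobut-2-en-1-one | COC1=C(OC)C(O)(C#C)C1=O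
F6 | step 5 | racemic 4-ethenyl-4-hydroxy-2,3-dimethoxycyclobut-2-en-1-one | COC1=C(OC)C(O)(C=C)C1=O
A1 | alternative 1 | (E)-3-(2,3,4,5-tetramethoxyphenyl)-1-(2,4,6-trihydroxyphenyl)prop-2-en-1-one | O=C(/C=C/c1cc(OC)c(OC)c(OC)c1OC)c1c(O)cc(O)cc1O
A2 | alternative 1 | 4-hydroxy-6-[(E)-2-oxo-4-(2,3,4,5-tetramethoxyphenyl)but-3-en-1-yl]-2H-pyran-2-one | COc1cc(/C=C/C(=O)Cc2cc(O)cc(=O)o2)c(OC)c(OC)c1OC
A3 | alternative 1 | methyl (E)-3,5,7-trioxo-9-(2,3,4,5-tetramethoxyphenyl)non-8-enoate | COC(=O)CC(=O)CC(=O)CC(=O)/C=C/c1cc(OC)c(OC)c(OC)c1OC
A4 | alternative 2 | 1-[2,4-bis(benzyloxy)-6-hydroxyphenyl]-3-(2,3,4,5-tetramethoxyphenyl)prop-2-yn-1-one | O=C(C#Cc1cc(OC)c(OC)c(OC)c1OC)c1c(O)cc(OCc2ccccc2)cc1OCc1ccccc1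
A5 | alternative 2 | 3-(2,3,4,5-tetramethoxyphenyl)prop-2-ynoic acid | COc1cc(C#CC(=O)O)c(OC)c(OC)c1OC
A6 | alternative 2 | 3,5-bis(benzyloxy)-2-(trimethylsilyl)phenyl trifluoromethanesulfonate | C[Si](C)(C)c1c(OCc2ccccc2)cc(OCc2ccccc2)cc1OS(=O)(=O)C(F)(F)F
A7 | alternative 3 | 5,7-difluoro-2-(2,3,4,5-tetramethoxyphenyl)-4H-chromen-4-one | O=c1cc(-c2cc(OC)c(OC)c(OC)c2OC)oc2cc(F)cc(F)c12
A8 | alternative 3 | 1-(2,3,4,5-tetramethoxyphenyl)-3-(2,4,6-trifluorophenyl)propane-1,3-dione | COc1cc(C(=O)CC(=O)c2c(F)cc(F)cc2F)c(OC)c(OC)c1OC
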